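**Retrosynthetic overview**
- The caffeate is put on C3 last, by Mitsunobu inversion of a 3α-allylic alcohol that comes from SeO2 oxidation next to the C4=C15 exocyclic methylene; C7 and C8 come from a thermodynamic dissolving-metal reduction of a 7(11)-en-8-one.
- Ring A shows the triad 1β-OH / quaternary C10–CH3 / C4=C15 methylene on a trans C5–C10 fusion. This is the signature of a 1,10-epoxygermacra-4-ene, in which C10 and C5 face each other across the ten-membered ring (crossed E,E-1,5-diene), so the C5–C10 bond is disconnected to (1R,10R)-1,10-epoxygermacrone.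
- Ring order: the ten-membered carbocycle is bought (germacrone, achiral); the oxirane is set by catalytic asymmetric epoxidation; one transannular radical cyclisation then closes rings A and B of the decalin together and relays the oxirane configuration to C1, C10 and C5.
- C7, C8 and C3 follow by substrate control on the rigid trans-decalin.

Key step: step 2

Remark: germacrone is taken as the purchasable achiral C15 starting material, and the target is read as the (1R,3S,5S,7R,8S,10R) isomer, i.e. 1β,8α-dihydroxy-3β-caffeoyloxy-5α-eudesm-4(15)-ene with 7β-isopropyl and 10β-methyl.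

**Step 1**
Reactants: 1 germacrone, (3E,7E)-3,7-dimethyl-10-(propan-2-ylidene)cyclodeca-3,7-dien-1-one
Product: 2 (1R,10R)-1,10-epoxygermacra-4(E),7(11)-dien-8-one
Conditions: 1,2:4,5-di-O-isopropylidene-β-D-erythro-2,3-hexodiulo-2,6-pyranose (0.3 equiv), Oxone (2KHSO5·KHSO4·K2SO4), K2CO3, Bu4NHSO4, MeCN/CH2(OMe)2/aq. Na2B4O7 buffer, −10 to 0 °C, stopped at partial conversion; chromatography
Reagents that add atoms: potassium peroxymonosulfate (KHSO5), [K+].[O-]S(=O)(=O)OO
Why: Shi epoxidation: the chiral dioxirane, which gives (R,R)-oxides from E-olefins, can reach only the outer face of a ring olefin and so selects between the rapidly interconverting enantiomeric crossed conformers of achiral germacrone, setting C1 and C10 together, while the cross-conjugated 7(11)-olefin is too electron-poor to react; the more electron-rich 4,5-olefin is expected to compete, which is why conversion is held low and the regioisomeric oxide is removed by chromatography.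

**Step 2**
Reactants: 2 (1R,10R)-1,10-epoxygermacra-4(E),7(11)-dien-8-one
Product: 3 (1R,5S,10R)-1-hydroxyeudesma-4(15),7(11)-dien-8-one (1β-OH, 5α-H, 10β-CH3)
Conditions: Cp2TiCl2 (2.5 equiv), Mn dust, THF (dry, degassed), rt, slow addition of 2; then 1 M HCl
Reagents that add atoms: none
Why: Cp2TiCl (trivalent titanium) opens the oxirane homolytically at the tertiary carbon to a β-titanoxy C10 radical, which adds across the ring to C5 of the 4,5-olefin; the tertiary C4 radical is captured by a second Cp2TiCl and loses a β-hydrogen from C15 to leave the exocyclic methylene. The closest known reaction type is the titanocene-mediated reductive opening and transannular radical cyclisation of 1,10-epoxygermacra-4-enes to 1β-hydroxyeudesm-4(15)-enes, the radical counterpart of the cationic germacrane-to-eudesmane step of the biosynthesis. The single C5–C10 bond divides the ten-membered ring into rings A and B; the closure is 6-endo-trig with respect to ring A and 6-exo-trig with respect to ring B. C1 keeps the configuration fixed in step 1, while C10 and C5 are set by the chair–chair transition state of the crossed E,E conformer, in which the C1–O bond is pseudo-equatorial and the C10 methyl and C5 hydrogen end on opposite faces (trans-decalin). The step needs C–O cleavage at C10 and not C1, C–C bond formation faster than reduction or elimination of the first radical, and termination to the 4(15)-olefin and not the 3- or 4-ene; the tertiary radical, the short transannular C10···C5 distance and the anhydrous medium without a hydrogen-atom donor secure these in turn.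

**Step 3**
Reactants: 3 (1R,5S,10R)-1-hydroxyeudesma-4(15),7(11)-dien-8-one
Product: 5 (1R,5S,7R,8S,10R)-eudesm-4(15)-ene-1,8-diol (1β,8α-diol, 7β-isopropyl), via 1β-hydroxyeudesm-4(15)-en-8-one 4 (not isolated)
Conditions: Li (excess), NH3(l)/THF, MeOH, −78 to −33 °C; then NH4Cl
Reagents that add atoms: none
Why: Dissolving-metal reduction of the pulegone-to-menthol type: the enone is reduced to its enolate, methanol protonates it axially at C7 so that the isopropyl group becomes equatorial (7β), and ketone 4 is reduced further under thermodynamic control to the equatorial 8α-alcohol trans to the isopropyl group, while the isolated exocyclic olefin is untouched.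

**Step 4**
Reactants: 5 (1R,5S,7R,8S,10R)-eudesm-4(15)-ene-1,8-diol
Product: 6 (1R,5S,7R,8S,10R)-1,8-bis(tert-butyldimethylsilyloxy)eudesm-4(15)-ene
Conditions: TBSOTf, 2,6-lutidine, CH2Cl2, 0 °C to rt
Reagents that add atoms: tert-butyldimethylsilyl trifluoromethanesulfonate (TBSOTf), CC(C)(C)[Si](C)(C)OS(=O)(=O)C(F)(F)F
Why: Silylation with the silyl triflate and a hindered base covers both secondary alcohols, including the neopentyl-type C1–OH, so that only the allylic C3–OH made next can be acylated.

**Step 5**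
Reactants: 6 (1R,5S,7R,8S,10R)-1,8-bis(tert-butyldimethylsilyloxy)eudesm-4(15)-ene
Product: 7 (1R,3R,5S,7R,8S,10R)-1,8-bis(tert-butyldimethylsilyloxy)eudesm-4(15)-en-3-ol (3α-OH, axial)
Conditions: SeO2 (0.5 equiv), t-BuOOH, CH2Cl2, rt
Reagents that add atoms: tert-butyl hydroperoxide, CC(C)(C)OO (terminal oxidant); selenium dioxide, O=[Se]=O (transfers the oxygen atom)
Why: SeO2 allylic hydroxylation (ene reaction at the exocyclic methylene, then [2,3]-sigmatropic shift) should occur at the ring CH2 (C3) and not at the tertiary C5–H, and should deliver oxygen axially on the α-face to give the 3α-alcohol with the exocyclic double bond restored.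

**Step 6**
Reactants: 8 caffeic acid, (E)-3-(3,4-dihydroxyphenyl)prop-2-enoic acid
Product: 10 (E)-3-[3,4-bis(tert-butyldimethylsilyloxy)phenyl]prop-2-enoic acid, via tris-silylated silyl ester 9 (not isolated)
Conditions: TBSCl, imidazole, DMF, rt; then AcOH/THF/H2O, rt
Reagents that add atoms: tert-butyldimethylsilyl chloride (TBSCl), CC(C)(C)[Si](C)(C)Cl
Why: Exhaustive silylation followed by selective hydrolysis of the labile silyl ester keeps the two phenolic silyl ethers and frees the carboxylic acid needed as the Mitsunobu pronucleophile.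

**Step 7**
Reactants: 7 (1R,3R,5S,7R,8S,10R)-1,8-bis(tert-butyldimethylsilyloxy)eudesm-4(15)-en-3-ol; 10 (E)-3-[3,4-bis(tert-butyldimethylsilyloxy)phenyl]prop-2-enoic acid
Product: 11 (1R,3S,5S,7R,8S,10R)-1,8-bis(tert-butyldimethylsilyloxy)eudesm-4(15)-en-3-yl (E)-3-[3,4-bis(tert-butyldimethylsilyloxy)phenyl]prop-2-enoate
Conditions: PPh3, DIAD, toluene/THF, 0 °C to rt
Reagents that add atoms: none
Why: Mitsunobu esterification: the axial allylic 3α-alcohol is activated as its alkoxyphosphonium salt and displaced by the carboxylate from the equatorial direction with inversion, which sets the 3β (3S) ester directly.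

**Step 8**
Reactants: 11 (1R,3S,5S,7R,8S,10R)-1,8-bis(tert-butyldimethylsilyloxy)eudesm-4(15)-en-3-yl (E)-3-[3,4-bis(tert-butyldimethylsilyloxy)phenyl]prop-2-enoate
Product: 12 CNP0264533.1, (1R,3S,5S,7R,8S,10R)-1,8-dihydroxyeudesm-4(15)-en-3-yl (E)-3-(3,4-dihydroxyphenyl)prop-2-enoate
Conditions: HF·pyridine, pyridine/THF, 0 °C to rt
Reagents that add atoms: none
Why: Buffered HF desilylation cleaves the two aryl and two alkyl silyl ethers without base, so the allylic cinnamate should neither hydrolyse nor migrate to the 1,3-related C1–OH.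

**Compound list**
1 | germacrone, (3E,7E)-3,7-dimethyl-10-(propan-2-ylidene)cyclodeca-3,7-dien-1-one | C/C1=C\CC(=C(C)C)C(=O)C/C(C)=C/CC1 | starting material
2 | (1R,10R)-1,10-epoxygermacra-4(E),7(11)-dien-8-one | C/C1=C\CC(=C(C)C)C(=O)C[C@@]2(C)O[C@@H]2CC1 | intermediate
3 | (1R,5S,10R)-1-hydroxyeudesma-4(15),7(11)-dien-8-one | C=C1CC[C@@H](O)[C@]2(C)CC(=O)C(=C(C)C)C[C@@H]12 | intermediate
4 | (1R,5S,7R,10R)-1-hydroxyeudesm-4(15)-en-8-one | C=C1CC[C@@H](O)[C@]2(C)CC(=O)[C@@H](C(C)C)C[C@@H]12 | intermediate
5 | (1R,5S,7R,8S,10R)-eudesm-4(15)-ene-1,8-diol | C=C1CC[C@@H](O)[C@]2(C)C[C@H](O)[C@@H](C(C)C)C[C@@H]12 | intermediate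
6 | (1R,5S,7R,8S,10R)-1,8-bis(tert-butyldimethylsilyloxy)eudesm-4(15)-ene | C=C1CC[C@@H](O[Si](C)(C)C(C)(C)C)[C@]2(C)C[C@H](O[Si](C)(C)C(C)(C)C)[C@@H](C(C)C)C[C@@H]12 | intermediate
7 | (1R,3R,5S,7R,8S,10R)-1,8-bis(tert-butyldimethylsilyloxy)eudesm-4(15)-en-3-ol | C=C1[C@H](O)C[C@@H](O[Si](C)(C)C(C)(C)C)[C@]2(C)C[C@H](O[Si](C)(C)C(C)(C)C)[C@@H](C(C)C)C[C@@H]12 | intermediate
8 | caffeic acid | OC(=O)/C=C/c1ccc(O)c(O)c1 | starting material
9 | tert-butyldimethylsilyl (E)-3-[3,4-bis(tert-butyldimethylsilyloxy)phenyl]prop-2-enoate | CC(C)(C)[Si](C)(C)OC(=O)/C=C/c1ccc(O[Si](C)(C)C(C)(C)C)c(O[Si](C)(C)C(C)(C)C)c1 | intermediate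
10 | (E)-3-[3,4-bis(tert-butyldimethylsilyloxy)phenyl]prop-2-enoic acid | OC(=O)/C=C/c1ccc(O[Si](C)(C)C(C)(C)C)c(O[Si](C)(C)C(C)(C)C)c1 | intermediate
11 | (1R,3S,5S,7R,8S,10R)-1,8-bis(tert-butyldimethylsilyloxy)eudesm-4(15)-en-3-yl (E)-3-[3,4-bis(tert-butyldimethylsilyloxy)phenyl]prop-2-enoate | C=C1[C@@H](OC(=O)/C=C/c2ccc(O[Si](C)(C)C(C)(C)C)c(O[Si](C)(C)C(C)(C)C)c2)C[C@@H](O[Si](C)(C)C(C)(C)C)[C@]2(C)C[C@H](O[Si](C)(C)C(C)(C)C)[C@@H](C(C)C)C[C@@H]12 | intermediate
12 | CNP0264533.1 | C=C1[C@@H](OC(=O)/C=C/c2ccc(O)c(O)c2)C[C@@H](O)[C@]2(C)C[C@H](O)[C@@H](C(C)C)C[C@@H]12 | target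

**Step count**
Total: 8 steps. Longest linear sequence: 7 steps (steps 1, 2, 3, 4, 5, 7, 8).

**Steps most likely to fail**

Step 1. The oxidant may react faster at the more electron-rich 4,5-olefin than at the 1(10)-olefin, which is β,γ to the ketone; double epoxidation, base-induced opening of the β,γ-epoxy ketone and poor discrimination between the two planar-chiral conformers are further risks. The fallback places the oxirane by hydroxyl direction and parts the antipodes later; it sets out from 1 and returns at 5. Li/NH3/MeOH (as in step 3) should reduce 1 to racemic 7,8-anti (7R*,8S*)-germacra-1(10),4-dien-8-ol F1, the isomer with both substituents pseudo-equatorial. VO(acac)2/t-BuOOH should then epoxidise only the homoallylic 1(10)-olefin, on the outer face of that conformer, to racemic (1R*,7R*,8S*,10R*)-1,10-epoxygermacr-4-en-8-ol F2. Cp2TiCl as in step 2 should convert F2 into racemic 5, that is 5 together with its enantiomer ent-5 F3. Acylation with vinyl acetate catalysed by Candida antarctica lipase B, a resolution of the menthol type, should esterify the antipode as 8-O-acetyl-ent-5 F4 and leave 5.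

Step 7. The activated allylic alcohol may be attacked at C15 (SN2′ transposition to a primary ester with a ring double bond) or may eliminate to a diene instead of undergoing clean inversion at C3. The fallback inverts by oxidation and reduction and then acylates with retention; it sets out from 7 and returns at 11. Dess–Martin periodinane should give 1β,8α-bis(tert-butyldimethylsilyloxy)eudesm-4(15)-en-3-one F8. Luche reduction (NaBH4, CeCl3·7H2O, MeOH, −78 °C) with axial hydride delivery on the α-face should give the equatorial 3β-alcohol, 1β,8α-bis(tert-butyldimethylsilyloxy)eudesm-4(15)-en-3β-ol F9. Steglich esterification (EDC·HCl, DMAP, CH2Cl2) of F9 with 10 should give 11.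

Step 5. Hydroxylation may go to the tertiary allylic C5–H, run on to the enone, or give the wrong C3 epimer. The fallback introduces the C3 oxygen through a ketone; it sets out from 6 and returns at 7. Ozonolysis (O3, CH2Cl2/MeOH, −78 °C; Me2S) should give 1β,8α-bis(tert-butyldimethylsilyloxy)-15-nor-5α-eudesman-4-one F5. Kinetic enolisation at the C3 methylene (LDA, TMSCl, THF, −78 °C) should give the Δ3 trimethylsilyl enol ether F6. Rubottom oxidation (mCPBA, NaHCO3; mild acid work-up) on the α-face, opposite the axial C10 methyl, should give 3α-hydroxy-1β,8α-bis(tert-butyldimethylsilyloxy)-15-nor-5α-eudesman-4-one F7. Non-basic Petasis methylenation with Cp2TiMe2 (excess, toluene, 65 °C) should then give 7 without epimerising the α-ketol.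

**Further compounds**
F1 | step 1 | racemic (7R*,8S*)-germacra-1(10),4-dien-8-ol (the enantiomer leading to 5 is drawn) | C/C1=C\C[C@H](C(C)C)[C@@H](O)C/C(C)=C/CC1
F2 | step 1 | racemic (1R*,7R*,8S*,10R*)-1,10-epoxygermacr-4-en-8-ol (the enantiomer leading to 5 is drawn) | C/C1=C\C[C@H](C(C)C)[C@@H](O)C[C@@]2(C)O[C@@H]2CC1
F3 | step 1 | ent-5, (1S,5R,7S,8R,10S)-eudesm-4(15)-ene-1,8-diol | C=C1CC[C@H](O)[C@@]2(C)C[C@@H](O)[C@H](C(C)C)C[C@H]12
F4 | step 1 | 8-O-acetyl-ent-5 | C=C1CC[C@H](O)[C@@]2(C)C[C@@H](OC(C)=O)[C@H](C(C)C)C[C@H]12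
F5 | step 5 | 1β,8α-bis(tert-butyldimethylsilyloxy)-15-nor-5α-eudesman-4-one | O=C1CC[C@@H](O[Si](C)(C)C(C)(C)C)[C@]2(C)C[C@H](O[Si](C)(C)C(C)(C)C)[C@@H](C(C)C)C[C@@H]12
F6 | step 5 | 1β,8α-bis(tert-butyldimethylsilyloxy)-4-(trimethylsilyloxy)-15-nor-5α-eudesm-3-ene | C[Si](C)(C)OC1=CC[C@@H](O[Si](C)(C)C(C)(C)C)[C@]2(C)C[C@H](O[Si](C)(C)C(C)(C)C)[C@@H](C(C)C)C[C@@H]12
F7 | step 5 | 3α-hydroxy-1β,8α-bis(tert-butyldimethylsilyloxy)-15-nor-5α-eudesman-4-one | O=C1[C@H](O)C[C@@H](O[Si](C)(C)C(C)(C)C)[C@]2(C)C[C@H](O[Si](C)(C)C(C)(C)C)[C@@H](C(C)C)C[C@@H]12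
F8 | step 7 | 1β,8α-bis(tert-butyldimethylsilyloxy)eudesm-4(15)-en-3-one | C=C1C(=O)C[C@@H](O[Si](C)(C)C(C)(C)C)[C@]2(C)C[C@H](O[Si](C)(C)C(C)(C)C)[C@@H](C(C)C)C[C@@H]12
F9 | step 7 | 1β,8α-bis(tert-butyldimethylsilyloxy)eudesm-4(15)-en-3β-ol | C=C1[C@@H](O)C[C@@H](O[Si](C)(C)C(C)(C)C)[C@]2(C)C[C@H](O[Si](C)(C)C(C)(C)C)[C@@H](C(C)C)C[C@@H]12
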